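**Retrosynthetic overview**

1. Late cuts: the C2 senecioate (Steglich esterification), the C12–C13 bond (lithiation–borylation of a C12 pinacol boronate with the carbamate of (R)-but-3-en-2-ol, then oxidation) and the C7=C8 alkene (thermodynamic enol triflate of a C7 ketone, reduced with formate under palladium catalysis).
2. Feature used: C5 and C10 are the adjacent fusion atoms of rings A and B, and C9, next to C10 in ring B, carries C11. Cutting C5–C10 and C8–C9 together opens both rings to a 3-methyldeca-2,7,9-trienal: enal C11(=O)–C9=C10, 2-siloxydiene C5=C6–C7(OSi)=C8–C17, tether C1–C4 with the C2 silyl ether and the C4 gem-dimethyl group.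
3. Ring order: rings A and B form together in one intramolecular Diels–Alder step (ring B as the new cyclohexene, ring A through the tether); no other ring is made.
4. The trienal comes from an asymmetric vinylogous Mukaiyama aldol (C1–C2 bond, sets C2) and a Horner–Wadsworth–Emmons reaction (C5=C6).

Key step: step 10

Remark on numbering: labdane numbering is used for the bicyclic compounds (ring A = C1–C5, C10; ring B = C5–C10; side chain C11–C16 on C9; C17 on C8; C18 and C19 on C4; C20 on C10). Open-chain compounds carry their own IUPAC locants.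

Assumptions: 1, 3, 10, 22 and 29 are bought. Ketene acetal 5 is used as its mixture of geometric isomers and ketone 18 may be a mixture at C8; neither matters later. The (S,S)-catalyst of step 3 is taken to add the dienolate to the Si face of 2; if MTPA ester analysis of 6 shows the opposite sense, the (R,R)-catalyst is used.

**Route**

Step 1
Reactants: 1 methyl 3,3-dimethylpent-4-enoate
Product: 2 3,3-dimethylpent-4-enal
Conditions: iBu2AlH (1.05 equiv), CH2Cl2, −78 °C; MeOH quench, aqueous potassium sodium tartrate; carried on as a dried CH2Cl2 solution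
Reagents that add atoms: none
Why: Partial ester reduction with diisobutylaluminium hydride at −78 °C stops at the aluminium hemiacetal, which releases the (volatile) aldehyde on work-up.

Step 2
Reactants: 3 methyl 3-methylbut-2-enoate
Product: 5 tert-butyl[(1-methoxy-3-methylbuta-1,3-dien-1-yl)oxy]dimethylsilane, via lithium dienolate 4 (not isolated)
Conditions: LiN(iPr)2, THF, −78 °C; then TBSCl, DMPU, −78 °C to rt; distillation
Reagents that add atoms: tert-butyldimethylsilyl chloride, CC(C)(C)[Si](C)(C)Cl
Why: γ-Deprotonation of the senecioate gives the extended dienolate, which is silylated on oxygen (silyl ketene acetal formation).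

Step 3
Reactants: 2 3,3-dimethylpent-4-enal; 5 tert-butyl[(1-methoxy-3-methylbuta-1,3-dien-1-yl)oxy]dimethylsilane
Product: 6 methyl (2E,5S)-5-hydroxy-3,7,7-trimethylnona-2,8-dienoate
Conditions: SiCl4 (1.1 equiv), (S,S)-bis(phosphoramide) catalyst [pentane-1,5-diyl-linked, from (S)-N,N'-dimethyl-1,1'-binaphthyl-2,2'-diamine] (5 mol %), iPr2NEt (cat.), CH2Cl2, −78 °C; aqueous KF/NaHCO3
Reagents that add atoms: none
Why: Catalytic enantioselective vinylogous Mukaiyama aldol reaction, in which the chiral phosphoramide-bound chlorosilyl cation activates the aldehyde and the dienolate attacks through its γ-carbon on the Si face, setting the carbinol centre (the future C2) as S and giving the E enoate from the s-trans dienolate.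

Step 4
Reactants: 6 methyl (2E,5S)-5-hydroxy-3,7,7-trimethylnona-2,8-dienoate
Product: 7 methyl (2E,5S)-5-[(tert-butyldimethylsilyl)oxy]-3,7,7-trimethylnona-2,8-dienoate
Conditions: TBSOTf, 2,6-lutidine, CH2Cl2, −78 to 0 °C
Reagents that add atoms: tert-butyldimethylsilyl trifluoromethanesulfonate, CC(C)(C)[Si](C)(C)OS(=O)(=O)C(F)(F)F
Why: Silylation of the secondary alcohol with the silyl triflate and a hindered base is fast and leaves the stereocentre untouched; the ether also blocks any later oxa-Michael addition to the enone.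

Step 5
Reactants: 7 methyl (2E,5S)-5-[(tert-butyldimethylsilyl)oxy]-3,7,7-trimethylnona-2,8-dienoate
Product: 9 methyl (2E,5S)-5-[(tert-butyldimethylsilyl)oxy]-3,7,7-trimethyl-8-oxooct-2-enoate, via diol 8 (not isolated)
Conditions: OsO4 (2 mol %), NaIO4 (4 equiv), 2,6-lutidine (2 equiv), dioxane/H2O 3:1, rt
Reagents that add atoms: OsO4, O=[Os](=O)(=O)=O; NaIO4, [Na+].[O-]I(=O)(=O)=O
Why: Lemieux–Johnson oxidative cleavage, in which electrophilic OsO4 dihydroxylates the isolated monosubstituted alkene much faster than the conjugated trisubstituted enoate and periodate cleaves the diol to the non-enolisable aldehyde.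

Step 6
Reactants: 9 methyl (2E,5S)-5-[(tert-butyldimethylsilyl)oxy]-3,7,7-trimethyl-8-oxooct-2-enoate; 10 diethyl (2-oxobutyl)phosphonate
Product: 12 methyl (2E,5S,8E)-5-[(tert-butyldimethylsilyl)oxy]-3,7,7-trimethyl-10-oxododeca-2,8-dienoate, via sodium phosphonate 11 (not isolated)
Conditions: 10, NaH, THF, 0 °C; then 9, 0 °C to rt
Reagents that add atoms: none
Why: Horner–Wadsworth–Emmons reaction of a stabilised β-keto phosphonate anion with an α-quaternary aldehyde that cannot enolise gives the E enone; the enoate is not deprotonated by this weakly basic anion.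

Step 7
Reactants: 12 methyl (2E,5S,8E)-5-[(tert-butyldimethylsilyl)oxy]-3,7,7-trimethyl-10-oxododeca-2,8-dienoate
Product: 13 methyl (2E,5S,8E,10Z)-5,10-bis[(tert-butyldimethylsilyl)oxy]-3,7,7-trimethyldodeca-2,8,10-trienoate
Conditions: TBSOTf (1.2 equiv), Et3N (2 equiv), CH2Cl2, −78 to 0 °C; pH 7 buffer; Et3N-deactivated silica
Reagents that add atoms: tert-butyldimethylsilyl trifluoromethanesulfonate, CC(C)(C)[Si](C)(C)OS(=O)(=O)C(F)(F)F
Why: Soft enolisation of the ethyl ketone (silyl triflate and amine) can only occur at the ethyl CH2, because the γ-carbon is quaternary, and gives the Z silyl enol ether of the 2-siloxydiene, while the less acidic ester is left alone at low temperature.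

Step 8
Reactants: 13 methyl (2E,5S,8E,10Z)-5,10-bis[(tert-butyldimethylsilyl)oxy]-3,7,7-trimethyldodeca-2,8,10-trienoate
Product: 14 (2E,5S,8E,10Z)-5,10-bis[(tert-butyldimethylsilyl)oxy]-3,7,7-trimethyldodeca-2,8,10-trien-1-ol
Conditions: iBu2AlH (2.2 equiv), CH2Cl2, −78 °C; aqueous potassium sodium tartrate
Reagents that add atoms: none
Why: 1,2-Reduction of the enoate by diisobutylaluminium hydride gives the allylic alcohol, and the ketone is already masked as the silyl dienol ether, which survives the neutral work-up.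

Step 9
Reactants: 14 (2E,5S,8E,10Z)-5,10-bis[(tert-butyldimethylsilyl)oxy]-3,7,7-trimethyldodeca-2,8,10-trien-1-ol
Product: 15 (2E,5S,8E,10Z)-5,10-bis[(tert-butyldimethylsilyl)oxy]-3,7,7-trimethyldodeca-2,8,10-trienal
Conditions: MnO2 (activated, excess), CH2Cl2, rt; filtration; used at once
Reagents that add atoms: none
Why: Allylic oxidation with MnO2 is neutral and selective for the allylic alcohol, so the acid-sensitive dienol ether and the E geometry of the enal are kept.

Step 10
Reactants: 15 (2E,5S,8E,10Z)-5,10-bis[(tert-butyldimethylsilyl)oxy]-3,7,7-trimethyldodeca-2,8,10-trienal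
Product: 16 (1R,2S,4aR,7R,8aR)-3,7-bis[(tert-butyldimethylsilyl)oxy]-2,5,5,8a-tetramethyl-1,2,4a,5,6,7,8,8a-octahydronaphthalene-1-carbaldehyde (labdane numbering: C11 formyl on C9, C17 on C8, enol ether C6=C7; H-5 and O-2 on the face opposite C20; C11 and C17 on the face of C20)
Conditions: Me2AlCl (1.2 equiv), CH2Cl2 (0.01 M), −78 to −20 °C; Et3N, then aqueous NaHCO3
Reagents that add atoms: none
Why: Me2AlCl binds the formyl oxygen of the s-trans (E)-enal and lowers its LUMO, and a concerted but asynchronous [4+2] cycloaddition with the tethered 2-siloxydiene follows, the C5–C10 bond to the enal β-carbon leading; the closest known reaction type is the Lewis-acid-promoted type 1 intramolecular Diels–Alder reaction of deca-1,7,9-trienals. The siloxy group raises the diene HOMO but has its large coefficient at C8, so the regiochemistry rests on the tether alone; the electronically matched orientation would give a strained bridged bicyclo[4.3.1] skeleton and should not compete. Ring B closes as the cyclohexene of the cycloaddition (C5–C10 and C8–C9 formed suprafacially on both partners), and ring A closes as the six-membered fused ring through the four-carbon tether C1–C4 held in a chair. C9 and C10 follow from the E dienophile (C11 cis to C20), C5 from the endo transition state (formyl under the diene, tether anti) that Lewis acid complexation favours and that gives the trans ring fusion, and C8 from the Z enol ether (methyl outside, ending cis to C11), a centre that is erased later. The absolute sense comes from C2: in the chair tether the silyloxy group sits equatorial, since the axial position would clash with both the C10 methyl and the axial C4 methyl, and this fixes the diene face. The step needs endo over exo selectivity and enough reactivity to join quaternary C10 to neopentyl C5; aldehyde activation, the electron-rich diene and the gem-dimethyl effect at C4 serve this, and high dilution at low temperature suppresses intermolecular Mukaiyama-type additions of the silyl dienol ether.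

Step 11
Reactants: 16 the bicyclic C11 aldehyde
Product: 17 2,7-bis[(tert-butyldimethylsilyl)oxy]-13,14,15,16-tetranorlabda-6,11-diene (vinyl group C11=C12 on C9; stereocentres as in 16)
Conditions: Ph3PCH3Br, KN(SiMe3)2, THF, 0 °C; then 16, 0 °C to rt
Reagents that add atoms: methyltriphenylphosphonium bromide, C[P+](c1ccccc1)(c1ccccc1)c1ccccc1.[Br-]
Why: Wittig methylenation with the unstabilised ylide converts the formyl group into the C11=C12 vinyl group through the oxaphosphetane, without touching the silyl ethers and, at low temperature, without deprotonation at C9.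

Step 12
Reactants: 17 2,7-bis[(tert-butyldimethylsilyl)oxy]-13,14,15,16-tetranorlabda-6,11-diene
Product: 18 2-[(tert-butyldimethylsilyl)oxy]-13,14,15,16-tetranorlabd-11-en-7-one (C8 as in 16)
Conditions: Bu4NF (1.05 equiv), AcOH (1.2 equiv), THF, −20 to 0 °C
Reagents that add atoms: none
Why: Fluoride-induced cleavage of the silyl enol ether is far faster than that of the secondary alkyl silyl ether, because an enolate is the better leaving group on silicon, so the C7 ketone is released (protonation at C6) while the C2 ether stays.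

Step 13
Reactants: 18 2-[(tert-butyldimethylsilyl)oxy]-13,14,15,16-tetranorlabd-11-en-7-one
Product: 19 2-[(tert-butyldimethylsilyl)oxy]-13,14,15,16-tetranorlabda-7,11-dien-7-yl trifluoromethanesulfonate
Conditions: Tf2O (1.3 equiv), 2,6-di-tert-butyl-4-methylpyridine (1.5 equiv), CH2Cl2, 0 °C to rt
Reagents that add atoms: trifluoromethanesulfonic anhydride, O=S(=O)(OS(=O)(=O)C(F)(F)F)C(F)(F)F
Why: Thermodynamic enol triflate formation, in which O-triflation of the ketone followed by proton loss under a hindered pyridine favours the more substituted C7=C8 enol triflate and removes the C8 stereocentre.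

Step 14
Reactants: 19 the C7 enol triflate
Product: 20 2-[(tert-butyldimethylsilyl)oxy]-13,14,15,16-tetranorlabda-7,11-diene
Conditions: Pd(OAc)2 (5 mol %), PPh3 (10 mol %), HCO2H (2 equiv), Bu3N (3 equiv), DMF, 60 °C
Reagents that add atoms: none
Why: Palladium-catalysed formate reduction of an enol triflate: oxidative addition to zerovalent palladium formed in situ, exchange of triflate for formate, loss of CO2 and C–H reductive elimination replace OTf by H without moving the C7=C8 bond.

Step 15
Reactants: 20 2-[(tert-butyldimethylsilyl)oxy]-13,14,15,16-tetranorlabda-7,11-diene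
Product: 21 2-{2-[(tert-butyldimethylsilyl)oxy]-13,14,15,16-tetranorlabd-7-en-12-yl}-4,4,5,5-tetramethyl-1,3,2-dioxaborolane
Conditions: [Ir(cod)Cl]2 (1.5 mol %), Ph2PCH2PPh2 (3 mol %), pinacolborane (1.2 equiv), CH2Cl2, rt
Reagents that add atoms: pinacolborane, CC1(C)OBOC1(C)C
Why: Iridium-catalysed hydroboration of the monosubstituted alkene gives the linear (anti-Markovnikov) primary boronate, and the trisubstituted C7=C8 alkene does not react.

Step 16
Reactants: 22 (R)-but-3-en-2-ol
Product: 23 (R)-but-3-en-2-yl N,N-diisopropylcarbamate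
Conditions: iPr2NCOCl, Et3N, CH2Cl2, reflux
Reagents that add atoms: N,N-diisopropylcarbamoyl chloride, CC(C)N(C(C)C)C(=O)Cl
Why: O-Carbamoylation of the secondary allylic alcohol installs the directing and leaving group without touching the stereocentre.

Step 17
Reactants: 21 the C12 pinacol boronate; 23 (R)-but-3-en-2-yl N,N-diisopropylcarbamate
Product: 27 (13S)-2-[(tert-butyldimethylsilyl)oxy]labda-7,14-dien-13-ol, via lithiated carbamate 24 (not isolated), via boronate complex 25 (not isolated), via tertiary boronic ester 26 (not isolated)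
Conditions: 23 (1.3 equiv), sBuLi (1.2 equiv), TMEDA, Et2O, −78 °C; then 21, −78 °C to rt (MgBr2·OEt2/MeOH if migration is slow); then NaOH, H2O2, THF, 0 °C to rt
Reagents that add atoms: hydrogen peroxide, OO
Why: Lithiation–borylation: sBuLi/TMEDA removes the allylic proton α to oxygen with retention, boronate 21 adds at the α-carbon with retention, 1,2-migration of the C12 alkyl group with inversion expels the carbamate, and oxidation of the C–B bond with retention gives the tertiary allylic alcohol, so the R carbamate leads to 13S.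

Step 18
Reactants: 27 (13S)-2-[(tert-butyldimethylsilyl)oxy]labda-7,14-dien-13-ol
Product: 28 (2R,5R,9R,10R,13S)-labda-7,14-diene-2,13-diol
Conditions: Bu4NF, THF, rt
Reagents that add atoms: none
Why: Fluoride desilylation frees the secondary C2 alcohol; neither alkene nor the tertiary allylic alcohol reacts.

Step 19
Reactants: 28 (2R,5R,9R,10R,13S)-labda-7,14-diene-2,13-diol; 29 3-methylbut-2-enoic acid
Product: 30 (2R,5R,9R,10R,13S)-13-hydroxylabda-7,14-dien-2-yl 3-methylbut-2-enoate (target)
Conditions: 29 (1.5 equiv), DCC, DMAP (0.1 equiv), CH2Cl2, 0 °C to rt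
Reagents that add atoms: none
Why: Steglich esterification acylates the equatorial secondary C2 alcohol through the acylpyridinium, while the hindered tertiary C13 alcohol stays free; catalytic DMAP at low temperature limits deconjugation of the senecioyl group.

**Compound list**

1 | methyl 3,3-dimethylpent-4-enoate | COC(=O)CC(C)(C)C=C | starting material
2 | 3,3-dimethylpent-4-enal | O=CCC(C)(C)C=C | intermediate
3 | methyl 3-methylbut-2-enoate | COC(=O)C=C(C)C | starting material
4 | lithium 1-methoxy-3-methylbuta-1,3-dien-1-olate | C=C(C)C=C(OC)[O-].[Li+] | intermediate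
5 | tert-butyl[(1-methoxy-3-methylbuta-1,3-dien-1-yl)oxy]dimethylsilane (mixture of ketene acetal isomers) | C=C(C)C=C(OC)O[Si](C)(C)C(C)(C)C | intermediate
6 | methyl (2E,5S)-5-hydroxy-3,7,7-trimethylnona-2,8-dienoate | COC(=O)/C=C(\C)C[C@H](O)CC(C)(C)C=C | intermediate
7 | methyl (2E,5S)-5-[(tert-butyldimethylsilyl)oxy]-3,7,7-trimethylnona-2,8-dienoate | COC(=O)/C=C(\C)C[C@H](O[Si](C)(C)C(C)(C)C)CC(C)(C)C=C | intermediate
8 | methyl (2E,5S)-5-[(tert-butyldimethylsilyl)oxy]-8,9-dihydroxy-3,7,7-trimethylnon-2-enoate (both C8 epimers) | COC(=O)/C=C(\C)C[C@H](O[Si](C)(C)C(C)(C)C)CC(C)(C)C(O)CO | intermediate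
9 | methyl (2E,5S)-5-[(tert-butyldimethylsilyl)oxy]-3,7,7-trimethyl-8-oxooct-2-enoate | COC(=O)/C=C(\C)C[C@H](O[Si](C)(C)C(C)(C)C)CC(C)(C)C=O | intermediate
10 | diethyl (2-oxobutyl)phosphonate | CCC(=O)CP(=O)(OCC)OCC | starting material
11 | sodium salt of diethyl (2-oxobutyl)phosphonate | CCC(=O)[CH-]P(=O)(OCC)OCC.[Na+] | intermediate
12 | methyl (2E,5S,8E)-5-[(tert-butyldimethylsilyl)oxy]-3,7,7-trimethyl-10-oxododeca-2,8-dienoate | COC(=O)/C=C(\C)C[C@H](O[Si](C)(C)C(C)(C)C)CC(C)(C)/C=C/C(=O)CC | intermediate
13 | methyl (2E,5S,8E,10Z)-5,10-bis[(tert-butyldimethylsilyl)oxy]-3,7,7-trimethyldodeca-2,8,10-trienoate | COC(=O)/C=C(\C)C[C@H](O[Si](C)(C)C(C)(C)C)CC(C)(C)/C=C/C(O[Si](C)(C)C(C)(C)C)=C/C | intermediate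
14 | (2E,5S,8E,10Z)-5,10-bis[(tert-butyldimethylsilyl)oxy]-3,7,7-trimethyldodeca-2,8,10-trien-1-ol | OC/C=C(\C)C[C@H](O[Si](C)(C)C(C)(C)C)CC(C)(C)/C=C/C(O[Si](C)(C)C(C)(C)C)=C/C | intermediate
15 | (2E,5S,8E,10Z)-5,10-bis[(tert-butyldimethylsilyl)oxy]-3,7,7-trimethyldodeca-2,8,10-trienal | O=C/C=C(\C)C[C@H](O[Si](C)(C)C(C)(C)C)CC(C)(C)/C=C/C(O[Si](C)(C)C(C)(C)C)=C/C | intermediate
16 | (1R,2S,4aR,7R,8aR)-3,7-bis[(tert-butyldimethylsilyl)oxy]-2,5,5,8a-tetramethyl-1,2,4a,5,6,7,8,8a-octahydronaphthalene-1-carbaldehyde | O=C[C@@H]1[C@H](C)C(O[Si](C)(C)C(C)(C)C)=C[C@@H]2C(C)(C)C[C@@H](O[Si](C)(C)C(C)(C)C)C[C@@]12C | intermediate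
17 | 2,7-bis[(tert-butyldimethylsilyl)oxy]-13,14,15,16-tetranorlabda-6,11-diene (stereocentres as in 16) | C=C[C@@H]1[C@H](C)C(O[Si](C)(C)C(C)(C)C)=C[C@@H]2C(C)(C)C[C@@H](O[Si](C)(C)C(C)(C)C)C[C@@]12C | intermediate
18 | 2-[(tert-butyldimethylsilyl)oxy]-13,14,15,16-tetranorlabd-11-en-7-one (C8 as in 16) | C=C[C@@H]1[C@H](C)C(=O)C[C@@H]2C(C)(C)C[C@@H](O[Si](C)(C)C(C)(C)C)C[C@@]12C | intermediate
19 | 2-[(tert-butyldimethylsilyl)oxy]-13,14,15,16-tetranorlabda-7,11-dien-7-yl trifluoromethanesulfonate | C=C[C@@H]1C(C)=C(OS(=O)(=O)C(F)(F)F)C[C@@H]2C(C)(C)C[C@@H](O[Si](C)(C)C(C)(C)C)C[C@@]12C | intermediate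
20 | 2-[(tert-butyldimethylsilyl)oxy]-13,14,15,16-tetranorlabda-7,11-diene | C=C[C@@H]1C(C)=CC[C@@H]2C(C)(C)C[C@@H](O[Si](C)(C)C(C)(C)C)C[C@@]12C | intermediate
21 | 2-{2-[(tert-butyldimethylsilyl)oxy]-13,14,15,16-tetranorlabd-7-en-12-yl}-4,4,5,5-tetramethyl-1,3,2-dioxaborolane | CC1(C)OB(CC[C@@H]2C(C)=CC[C@@H]3C(C)(C)C[C@@H](O[Si](C)(C)C(C)(C)C)C[C@@]23C)OC1(C)C | intermediate
22 | (R)-but-3-en-2-ol | C=C[C@@H](C)O | starting material
23 | (R)-but-3-en-2-yl N,N-diisopropylcarbamate | C=C[C@@H](C)OC(=O)N(C(C)C)C(C)C | intermediate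
24 | α-lithiated carbamate (lithium in place of the carbinol hydrogen, configuration retained) | C=C[C@@]([Li])(C)OC(=O)N(C(C)C)C(C)C | intermediate
25 | lithium boronate complex of 21 and 24 (boron on the carbamate carbon, configuration retained) | C=C[C@@]([B-]1(CC[C@@H]2C(C)=CC[C@@H]3C(C)(C)C[C@@H](O[Si](C)(C)C(C)(C)C)C[C@@]23C)OC(C)(C)C(C)(C)O1)(C)OC(=O)N(C(C)C)C(C)C.[Li+] | intermediate
26 | (13R)-2-[(tert-butyldimethylsilyl)oxy]-13-(4,4,5,5-tetramethyl-1,3,2-dioxaborolan-2-yl)labda-7,14-diene | C=C[C@](B1OC(C)(C)C(C)(C)O1)(C)CC[C@@H]2C(C)=CC[C@@H]3C(C)(C)C[C@@H](O[Si](C)(C)C(C)(C)C)C[C@@]23C | intermediate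
27 | (13S)-2-[(tert-butyldimethylsilyl)oxy]labda-7,14-dien-13-ol (2R,5R,9R,10R) | C=C[C@@](C)(O)CC[C@@H]1C(C)=CC[C@@H]2C(C)(C)C[C@@H](O[Si](C)(C)C(C)(C)C)C[C@@]12C | intermediate
28 | (2R,5R,9R,10R,13S)-labda-7,14-diene-2,13-diol | C=C[C@@](C)(O)CC[C@@H]1C(C)=CC[C@@H]2C(C)(C)C[C@@H](O)C[C@@]12C | intermediate
29 | 3-methylbut-2-enoic acid | CC(C)=CC(=O)O | starting material
30 | (2R,5R,9R,10R,13S)-13-hydroxylabda-7,14-dien-2-yl 3-methylbut-2-enoate | C=C[C@@](C)(O)CC[C@@H]1C(C)=CC[C@@H]2C(C)(C)C[C@@H](OC(=O)C=C(C)C)C[C@@]12C | target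

**Step count and risks**

Total steps: 19 (including the preparation of 5 and of 23). Longest linear sequence: 17 steps (1 to 30 through steps 1, 3–15 and 17–19).

Steps most likely to fail:

1. Step 10 (intramolecular Diels–Alder). The cycloaddition may stall or lose its endo preference, because the leading C5–C10 bond joins a quaternary to a neopentyl carbon and the siloxy group does not polarise the diene in the sense the tether demands. The Lewis acid may also strip the silyl dienol ether or start intermolecular Mukaiyama-type additions. Fallback: set out from trienoate 13 and use no Lewis acid. Heating 13 in toluene (about 170 °C, sealed vessel, BHT, a little N,O-bis(trimethylsilyl)acetamide as acid scavenger) should give, by thermal intramolecular Diels–Alder reaction of the enoate, the methyl ester cycloadduct F1, with the diastereomers separated at this stage. Reduction with iBu2AlH then gives the primary alcohol F2, and oxidation (Dess–Martin periodinane, NaHCO3) comes back to the route at aldehyde 16.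

2. Step 17 (lithiation–borylation). The lithiated allyl carbamate may be borylated at its γ-terminus, or the ate complex may revert before migration, which would lower regioselectivity and stereospecificity at C13. Fallback: set out from diene 20. Hydroboration with 9-BBN gives the B-alkyl borane F3, and a B-alkyl Suzuki–Miyaura coupling with (E)-3-iodobut-2-en-1-ol (Pd(dppf)Cl2, aqueous K3PO4, THF/DMF) gives the (E)-allylic alcohol F4. Sharpless asymmetric epoxidation (Ti(OiPr)4, diethyl L-(+)-tartrate, tBuOOH, 4 Å sieves, −20 °C) should give the (13S,14S)-epoxy alcohol F5, by analogy with geraniol. Iodination (I2, PPh3, imidazole) gives the epoxy iodide F6, and reductive opening with Zn in refluxing EtOH comes back to the route at tertiary allylic alcohol 27, with C13 set by the epoxidation.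

3. Step 13 (thermodynamic enol triflate). Triflation may follow kinetic enolisation toward C6 and give the C6=C7 regioisomer, which would place the alkene wrongly after reduction. Fallback: set out from ketone 18. Equilibrating silylation (TMSCl, NaI, Et3N, MeCN) gives the more substituted trimethylsilyl enol ether F7, which can be purified from its regioisomer. MeLi (THF, 0 °C) then releases the C7=C8 lithium enolate F8 regiospecifically, and trapping with PhNTf2 comes back to the route at enol triflate 19.

**Further compounds**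

F1 | step 10 | methyl ester cycloadduct (C11 methyl ester in place of the formyl group of 16) | COC(=O)[C@@H]1[C@H](C)C(O[Si](C)(C)C(C)(C)C)=C[C@@H]2C(C)(C)C[C@@H](O[Si](C)(C)C(C)(C)C)C[C@@]12C
F2 | step 10 | primary alcohol (C11 hydroxymethyl in place of the formyl group of 16) | OC[C@@H]1[C@H](C)C(O[Si](C)(C)C(C)(C)C)=C[C@@H]2C(C)(C)C[C@@H](O[Si](C)(C)C(C)(C)C)C[C@@]12C
F3 | step 17 | B-alkyl borane of 20 (9-borabicyclo[3.3.1]nonan-9-yl on C12) | C1CCC2CCCC1B2CC[C@@H]3C(C)=CC[C@@H]4C(C)(C)C[C@@H](O[Si](C)(C)C(C)(C)C)C[C@@]34C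
F4 | step 17 | (13E)-2-[(tert-butyldimethylsilyl)oxy]labda-7,13-dien-15-ol | OC/C=C(\C)CC[C@@H]1C(C)=CC[C@@H]2C(C)(C)C[C@@H](O[Si](C)(C)C(C)(C)C)C[C@@]12C
F5 | step 17 | (13S,14S)-2-[(tert-butyldimethylsilyl)oxy]-13,14-epoxylabd-7-en-15-ol | OC[C@@H]1O[C@@]1(C)CC[C@@H]2C(C)=CC[C@@H]3C(C)(C)C[C@@H](O[Si](C)(C)C(C)(C)C)C[C@@]23C
F6 | step 17 | 15-iodo-13,14-epoxide (same configuration as F5; descriptors 13S,14R by priority) | IC[C@@H]1O[C@@]1(C)CC[C@@H]2C(C)=CC[C@@H]3C(C)(C)C[C@@H](O[Si](C)(C)C(C)(C)C)C[C@@]23C
F7 | step 13 | 2-[(tert-butyldimethylsilyl)oxy]-7-[(trimethylsilyl)oxy]-13,14,15,16-tetranorlabda-7,11-diene | C=C[C@@H]1C(C)=C(O[Si](C)(C)C)C[C@@H]2C(C)(C)C[C@@H](O[Si](C)(C)C(C)(C)C)C[C@@]12C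
F8 | step 13 | lithium C7=C8 enolate of 18 | C=C[C@@H]1C(C)=C([O-])C[C@@H]2C(C)(C)C[C@@H](O[Si](C)(C)C(C)(C)C)C[C@@]12C.[Li+]
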